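The furanone ring (O1, C2, C3, C4, C5) is opened at C2–C3 and O1–C5. Lactone carbon C2 lies between aryl-bearing C3 and ring oxygen O1 on ylidene carbon C5 and has the oxidation level of carbon dioxide. One AgOAc/DBU operation on a 1,4-diarylbut-3-yn-2-one can therefore carboxylate the benzylic carbon and lactonise the new carboxylate onto the alkyne, making the ring and the Z-alkene together. The ynone already holds the chroman, the (R)-epoxide (set by Shi epoxidation) and both phenols as triisopropylsilyl ethers. It is assembled from a Corey–Fuchs acetylide and an arylacetic Weinreb amide, and buffered fluoride then releases the target.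

Key step: step 10

Remark: TIPS = triisopropylsilyl; the furanone is numbered O1, C2 (C=O), C3 (aryl), C4 (OH), C5 (ylidene); stannane 12 and the ketone catalyst of step 8 are assumed to be purchasable.

Step 1
Reactants: 1 resorcinol; 2 2-methylbut-3-en-2-ol
Product: 4 2,2-dimethylchroman-7-ol, via 4-prenylresorcinol 3 (not isolated)
Conditions: 1 (3 equiv), 2 (1 equiv), HCO2H, 80 °C
Reagents that add atoms: none
Why: Acid ionises the tertiary allylic alcohol to the prenyl cation, which should alkylate the excess resorcinol at its unhindered C4 (Friedel–Crafts prenylation), and the ortho-prenylphenol then closes by Markovnikov acid-catalysed hydroalkoxylation to the 2,2-dimethylchroman with the second hydroxyl at C7.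

Step 2
Reactants: 4 2,2-dimethylchroman-7-ol
Product: 6 7-hydroxy-2,2-dimethylchroman-6-carbaldehyde, via hydroxymethyl phenol 5 (not isolated)
Conditions: MgCl2, Et3N, (CH2O)n, MeCN, reflux; then 1 M HCl
Reagents that add atoms: paraformaldehyde (formaldehyde), C=O
Why: In this Casnati–Skattebøl ortho-formylation the magnesium phenoxide delivers formaldehyde only ortho to the hydroxyl, C6 (para to the ring oxygen, unhindered) should be preferred over C8, and the benzylic alkoxide is oxidised in the flask by hydride transfer to a second formaldehyde.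

Step 3
Reactants: 6 7-hydroxy-2,2-dimethylchroman-6-carbaldehyde
Product: 7 2,2-dimethyl-7-[(triisopropylsilyl)oxy]chroman-6-carbaldehyde
Conditions: TIPSCl, imidazole, DMF, 23 °C
Reagents that add atoms: chlorotri(propan-2-yl)silane (TIPSCl), CC(C)[Si](Cl)(C(C)C)C(C)C
Why: Imidazole-promoted silylation of the phenol installs a bulky silyl ether that should survive organolithium and amidine base and later keep this oxygen away from the neighbouring alkyne.

Step 4
Reactants: 7 2,2-dimethyl-7-[(triisopropylsilyl)oxy]chroman-6-carbaldehyde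
Product: 8 6-(2,2-dibromoethenyl)-2,2-dimethyl-7-[(triisopropylsilyl)oxy]chroman
Conditions: CBr4 (2 equiv), PPh3 (2 equiv), Zn (2 equiv), CH2Cl2, 23 °C; then 7, 23 °C
Reagents that add atoms: carbon tetrabromide, BrC(Br)(Br)Br
Why: Corey–Fuchs dibromo-olefination, a Wittig reaction of Ph3P=CBr2 generated with zinc, is essentially neutral and should leave the aryl silyl ether intact.

Step 5
Reactants: 9 (3-bromo-4-hydroxyphenyl)acetic acid
Product: 10 2-(3-bromo-4-hydroxyphenyl)-N-methoxy-N-methylacetamide
Conditions: MeNH(OMe)·HCl, EDC·HCl, HOBt, N-methylmorpholine, CH2Cl2–DMF, 0 → 23 °C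
Reagents that add atoms: N,O-dimethylhydroxylamine hydrochloride, CNOC.Cl
Why: Carbodiimide amide coupling through the HOBt active ester, in which the amine outcompetes the free phenol, gives the Weinreb amide that later stops acetylide addition at the ketone stage.

Step 6
Reactants: 10 2-(3-bromo-4-hydroxyphenyl)-N-methoxy-N-methylacetamide
Product: 11 2-{3-bromo-4-[(triisopropylsilyl)oxy]phenyl}-N-methoxy-N-methylacetamide
Conditions: TIPSCl, imidazole, DMF, 23 °C
Reagents that add atoms: chlorotri(propan-2-yl)silane (TIPSCl), CC(C)[Si](Cl)(C(C)C)C(C)C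
Why: Imidazole-promoted silylation masks the phenol as a base-stable, bulky silyl ether so that it cannot attack the epoxide made two steps later.

Step 7
Reactants: 11 2-{3-bromo-4-[(triisopropylsilyl)oxy]phenyl}-N-methoxy-N-methylacetamide; 12 tributyl(3-methylbut-2-en-1-yl)stannane
Product: 13 N-methoxy-N-methyl-2-{3-(3-methylbut-2-en-1-yl)-4-[(triisopropylsilyl)oxy]phenyl}acetamide
Conditions: Pd(PPh3)4 (5 mol%), DMF (degassed), 100 °C
Reagents that add atoms: tributyl(3-methylbut-2-en-1-yl)stannane (12), CCCC[Sn](CCCC)(CCCC)CC=C(C)C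
Why: In this Stille coupling, oxidative addition of the aryl bromide to zerovalent palladium, transmetalation from the prenylstannane and reductive elimination at the less substituted allyl terminus should give the linear prenyl arene without touching amide or silyl ether.

Step 8
Reactants: 13 N-methoxy-N-methyl-2-{3-(3-methylbut-2-en-1-yl)-4-[(triisopropylsilyl)oxy]phenyl}acetamide
Product: 14 2-{3-{[(2R)-3,3-dimethyloxiran-2-yl]methyl}-4-[(triisopropylsilyl)oxy]phenyl}-N-methoxy-N-methylacetamide
Conditions: 1,2:4,5-di-O-isopropylidene-β-D-erythro-2,3-hexodiulo-2,6-pyranose (0.3 equiv), Oxone (2KHSO5·KHSO4·K2SO4), K2CO3, Bu4NHSO4, aq. Na2B4O7 buffer, MeCN–CH2(OMe)2, 0 °C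
Reagents that add atoms: potassium peroxymonosulfate (KHSO5 of Oxone), [K+].[O-]S(=O)(=O)OO
Why: In this Shi epoxidation the chiral dioxirane formed from the D-fructose-derived ketone transfers oxygen through a spiro transition state to the alkene face that makes the oxirane CH carbon R (the only stereocentre of the target), and the cold, mildly basic medium should spare amide and aryl silyl ether.

Step 9
Reactants: 8 6-(2,2-dibromoethenyl)-2,2-dimethyl-7-[(triisopropylsilyl)oxy]chroman; 14 2-{3-{[(2R)-3,3-dimethyloxiran-2-yl]methyl}-4-[(triisopropylsilyl)oxy]phenyl}-N-methoxy-N-methylacetamide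
Product: 17 4-{2,2-dimethyl-7-[(triisopropylsilyl)oxy]chroman-6-yl}-1-{3-{[(2R)-3,3-dimethyloxiran-2-yl]methyl}-4-[(triisopropylsilyl)oxy]phenyl}but-3-yn-2-one, via lithium acetylide 15 (not isolated), via tetrahedral lithium alkoxide 16 (not isolated)
Conditions: 8 (1.3 equiv), n-BuLi (2.5 equiv), THF, −78 °C; then 14 (1.0 equiv), −78 → 0 °C; AcOH, −78 °C, then pH 7 buffer
Reagents that add atoms: none
Why: The second stage of the Corey–Fuchs sequence (bromine–lithium exchange, Fritsch–Buttenberg–Wiechell rearrangement, deprotonation) gives the lithium acetylide, whose addition to the Weinreb amide stops at the chelated tetrahedral alkoxide and releases the ynone only on quench (Weinreb ketone synthesis), while without a Lewis acid the acetylide should not open the trisubstituted epoxide.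

Step 10
Reactants: 17 4-{2,2-dimethyl-7-[(triisopropylsilyl)oxy]chroman-6-yl}-1-{3-{[(2R)-3,3-dimethyloxiran-2-yl]methyl}-4-[(triisopropylsilyl)oxy]phenyl}but-3-yn-2-one; 18 carbon dioxide
Product: 20 (5Z)-3-{3-{[(2R)-3,3-dimethyloxiran-2-yl]methyl}-4-[(triisopropylsilyl)oxy]phenyl}-5-({2,2-dimethyl-7-[(triisopropylsilyl)oxy]chroman-6-yl}methylidene)-4-hydroxyfuran-2(5H)-one, via β-keto carboxylate 19 (not isolated)
Conditions: AgOAc (0.3 equiv), DBU (3 equiv), CO2 (1 MPa), MeCN, 25 °C; then EtOAc/cold 5% aq. citric acid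
Reagents that add atoms: carbon dioxide (18), O=C=O
Why: DBU reversibly removes a proton from the CH2 of 17, which is acidified by both the ketone and the aryl ring, and the enolate carbon adds to CO2 to give β-keto carboxylate 19 (bond C2–C3); the silver cation then binds the alkyne and a carboxylate oxygen adds anti to the metal at the alkyne carbon next to the ketone, a 5-exo-dig closure that forms O1–C5, after which protonolysis of the C–Ag bond and enolisation give the tetronate. The closest known reaction type is the silver-catalysed carboxylative cyclisation of conjugated ynones with CO2 to 5-ylidene tetronic acids, applied here to a more substituted substrate. No stereocentre is created; the Z alkene follows from anti oxymetalation and retentive protonolysis, which place the chroman ring on the same side as O1, and the epoxide centre is remote and untouched. The step needs 5-exo rather than 6-endo closure (the latter would give the isomeric 4-hydroxy-2-pyranone), and this should be secured by the short three-atom tether, which holds the carboxylate oxygen next to the proximal alkyne carbon, and by the two oxygen donors of the chroman ring, which deactivate the distal carbon as a conjugate acceptor; formation of the stabilised tetronate anion also pulls the reversible carboxylation forward. The bulky 7-O-silyl ether keeps the ortho oxygen from adding to the activated alkyne (benzofuran formation), and the basic, halide-free medium should leave the epoxide and both aryl silyl ethers intact.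

Step 11
Reactants: 20 (5Z)-3-{3-{[(2R)-3,3-dimethyloxiran-2-yl]methyl}-4-[(triisopropylsilyl)oxy]phenyl}-5-({2,2-dimethyl-7-[(triisopropylsilyl)oxy]chroman-6-yl}methylidene)-4-hydroxyfuran-2(5H)-one
Product: 21 (5Z)-3-(3-{[(2R)-3,3-dimethyloxiran-2-yl]methyl}-4-hydroxyphenyl)-4-hydroxy-5-[(7-hydroxy-2,2-dimethylchroman-6-yl)methylidene]furan-2(5H)-one
Conditions: Bu4NF (3 equiv), AcOH (4 equiv), THF, 0 °C; pH 5 phosphate buffer work-up
Reagents that add atoms: none
Why: Fluoride cleaves both aryl silyl ethers through Si–F bond formation, and the acetic acid buffer should protonate each phenoxide as it forms so that it cannot open the neighbouring epoxide, while the Z-ylidene tetronic acid and the oxirane stereocentre are not affected.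

Compound list
1 | resorcinol (benzene-1,3-diol) | Oc1cccc(O)c1 | starting material
2 | 2-methylbut-3-en-2-ol | CC(C)(O)C=C | starting material
3 | 4-(3-methylbut-2-en-1-yl)benzene-1,3-diol (4-prenylresorcinol; not isolated) | CC(C)=CCc1ccc(O)cc1O | intermediate
4 | 2,2-dimethylchroman-7-ol (2,2-dimethyl-3,4-dihydro-2H-chromen-7-ol) | CC1(C)CCc2ccc(O)cc2O1 | intermediate
5 | 6-(hydroxymethyl)-2,2-dimethylchroman-7-ol (formed as its magnesium salt; not isolated) | CC1(C)CCc2cc(CO)c(O)cc2O1 | intermediate
6 | 7-hydroxy-2,2-dimethylchroman-6-carbaldehyde | CC1(C)CCc2cc(C=O)c(O)cc2O1 | intermediate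
7 | 2,2-dimethyl-7-[(triisopropylsilyl)oxy]chroman-6-carbaldehyde | CC1(C)CCc2cc(C=O)c(O[Si](C(C)C)(C(C)C)C(C)C)cc2O1 | intermediate
8 | 6-(2,2-dibromoethenyl)-2,2-dimethyl-7-[(triisopropylsilyl)oxy]chroman | CC1(C)CCc2cc(C=C(Br)Br)c(O[Si](C(C)C)(C(C)C)C(C)C)cc2O1 | intermediate
9 | (3-bromo-4-hydroxyphenyl)acetic acid | OC(=O)Cc1ccc(O)c(Br)c1 | starting material
10 | 2-(3-bromo-4-hydroxyphenyl)-N-methoxy-N-methylacetamide | CON(C)C(=O)Cc1ccc(O)c(Br)c1 | intermediate
11 | 2-{3-bromo-4-[(triisopropylsilyl)oxy]phenyl}-N-methoxy-N-methylacetamide | CON(C)C(=O)Cc1ccc(O[Si](C(C)C)(C(C)C)C(C)C)c(Br)c1 | intermediate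
12 | tributyl(3-methylbut-2-en-1-yl)stannane | CCCC[Sn](CCCC)(CCCC)CC=C(C)C | starting material
13 | N-methoxy-N-methyl-2-{3-(3-methylbut-2-en-1-yl)-4-[(triisopropylsilyl)oxy]phenyl}acetamide | CON(C)C(=O)Cc1ccc(O[Si](C(C)C)(C(C)C)C(C)C)c(CC=C(C)C)c1 | intermediate
14 | 2-{3-{[(2R)-3,3-dimethyloxiran-2-yl]methyl}-4-[(triisopropylsilyl)oxy]phenyl}-N-methoxy-N-methylacetamide | CON(C)C(=O)Cc1ccc(O[Si](C(C)C)(C(C)C)C(C)C)c(C[C@H]2OC2(C)C)c1 | intermediate
15 | ({2,2-dimethyl-7-[(triisopropylsilyl)oxy]chroman-6-yl}ethynyl)lithium (not isolated) | CC1(C)CCc2cc(C#C[Li])c(O[Si](C(C)C)(C(C)C)C(C)C)cc2O1 | intermediate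
16 | lithium alkoxide of the tetrahedral adduct of 15 and 14 (carbinol carbon unassigned; not isolated) | CC1(C)CCc2cc(C#CC(O[Li])(Cc3ccc(O[Si](C(C)C)(C(C)C)C(C)C)c(C[C@H]4OC4(C)C)c3)N(C)OC)c(O[Si](C(C)C)(C(C)C)C(C)C)cc2O1 | intermediate
17 | 4-{2,2-dimethyl-7-[(triisopropylsilyl)oxy]chroman-6-yl}-1-{3-{[(2R)-3,3-dimethyloxiran-2-yl]methyl}-4-[(triisopropylsilyl)oxy]phenyl}but-3-yn-2-one | CC1(C)CCc2cc(C#CC(=O)Cc3ccc(O[Si](C(C)C)(C(C)C)C(C)C)c(C[C@H]4OC4(C)C)c3)c(O[Si](C(C)C)(C(C)C)C(C)C)cc2O1 | intermediate
18 | carbon dioxide | O=C=O | starting material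
19 | β-keto carboxylate from 17 and CO2, as its DBU-H salt (α-carbon labile; not isolated) | CC1(C)CCc2cc(C#CC(=O)C(C(=O)[O-])c3ccc(O[Si](C(C)C)(C(C)C)C(C)C)c(C[C@H]4OC4(C)C)c3)c(O[Si](C(C)C)(C(C)C)C(C)C)cc2O1.C1CCC2=[NH+]CCCN2CC1 | intermediate
20 | (5Z)-3-{3-{[(2R)-3,3-dimethyloxiran-2-yl]methyl}-4-[(triisopropylsilyl)oxy]phenyl}-5-({2,2-dimethyl-7-[(triisopropylsilyl)oxy]chroman-6-yl}methylidene)-4-hydroxyfuran-2(5H)-one | CC1(C)CCc2cc(/C=C3\OC(=O)C(c4ccc(O[Si](C(C)C)(C(C)C)C(C)C)c(C[C@H]5OC5(C)C)c4)=C3O)c(O[Si](C(C)C)(C(C)C)C(C)C)cc2O1 | intermediate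
21 | (5Z)-3-(3-{[(2R)-3,3-dimethyloxiran-2-yl]methyl}-4-hydroxyphenyl)-4-hydroxy-5-[(7-hydroxy-2,2-dimethylchroman-6-yl)methylidene]furan-2(5H)-one | CC1(C)CCc2cc(/C=C3\OC(=O)C(c4ccc(O)c(C[C@H]5OC5(C)C)c4)=C3O)c(O)cc2O1 | target

Total step count: 11.
Longest linear sequence: 7 steps (steps 1–4 and 9–11 from resorcinol; the arm from 9, steps 5–11, is equally long).

Steps most likely to fail

Step 10. The carboxylate may close in the 6-endo sense onto the aryl-bearing alkyne carbon, the carboxylation may revert before ring closure, or the 7-O-silyl group may be lost and the freed oxygen may add to the alkyne. The fallback builds the ring by acylation chemistry that involves no alkyne. It sets out from 7 and 9 and returns at 20. Wittig reaction of 7 with the stabilised ylide 2,2-dimethyl-5-(triphenylphosphoranylidene)-1,3-dioxolan-4-one (toluene, 90 °C) should give mainly the Z-arylidene dioxolanone (5Z)-5-({2,2-dimethyl-7-[(triisopropylsilyl)oxy]chroman-6-yl}methylidene)-2,2-dimethyl-1,3-dioxolan-4-one F1. In parallel, 9 is taken through the ester series: Fischer esterification (MeOH, H2SO4) to methyl (3-bromo-4-hydroxyphenyl)acetate F2, silylation as in step 6 to methyl {3-bromo-4-[(triisopropylsilyl)oxy]phenyl}acetate F3, Stille prenylation with 12 as in step 7 to methyl {3-(3-methylbut-2-en-1-yl)-4-[(triisopropylsilyl)oxy]phenyl}acetate F4, and Shi epoxidation as in step 8 to methyl {3-{[(2R)-3,3-dimethyloxiran-2-yl]methyl}-4-[(triisopropylsilyl)oxy]phenyl}acetate F5. The lithium enolate of F5 (2 equiv, LiN(iPr)2, THF, −78 → 0 °C) then attacks the lactone carbonyl of F1 (Claisen acylation). Loss of acetone frees the enolate oxygen, which lactonises onto the methyl ester and should give 20 with the Z geometry carried over from F1.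

Step 11. The phenol next to the epoxide, or its phenoxide, may open the oxirane during or after desilylation, giving a dihydrobenzofuran or chromanol. The fallback releases the phenols by neutral acyl transfer. It sets out from 20 and returns at 21. Compound 20 is treated with Ac2O and Et3N, and Bu4NF is then added slowly at −20 °C with Ac2O in excess, so that each phenoxide is acetylated as it is unmasked. This should give the triacetate (5Z)-3-(4-acetoxy-3-{[(2R)-3,3-dimethyloxiran-2-yl]methyl}phenyl)-5-[(7-acetoxy-2,2-dimethylchroman-6-yl)methylidene]-2-oxo-2,5-dihydrofuran-4-yl acetate F6. Methanolysis of the two aryl acetates and the enol acetate with NH4OAc in aqueous MeOH at 23 °C then gives 21 at neutral pH without a phenoxide being present.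

Step 7. Oxidative addition may be slow next to the bulky silyl ether, and allyl transposition during prenyl transfer may give the reverse-prenyl isomer. The fallback brings in the five carbons as an allyl group plus a metathesis partner. It sets out from 11 and returns at 13. Suzuki–Miyaura coupling of 11 with allylboronic acid pinacol ester (PdCl2(dppf), K2CO3, dioxane–H2O, 80 °C) should give N-methoxy-N-methyl-2-{3-(prop-2-en-1-yl)-4-[(triisopropylsilyl)oxy]phenyl}acetamide F7. Olefin cross-metathesis of F7 with excess 2-methylbut-2-ene (second-generation Grubbs catalyst, CH2Cl2, 40 °C) then gives 13.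

Further compounds
F1 | step 10 | (5Z)-5-({2,2-dimethyl-7-[(triisopropylsilyl)oxy]chroman-6-yl}methylidene)-2,2-dimethyl-1,3-dioxolan-4-one | CC1(C)CCc2cc(/C=C3\OC(C)(C)OC3=O)c(O[Si](C(C)C)(C(C)C)C(C)C)cc2O1
F2 | step 10 | methyl (3-bromo-4-hydroxyphenyl)acetate | COC(=O)Cc1ccc(O)c(Br)c1
F3 | step 10 | methyl {3-bromo-4-[(triisopropylsilyl)oxy]phenyl}acetate | COC(=O)Cc1ccc(O[Si](C(C)C)(C(C)C)C(C)C)c(Br)c1
F4 | step 10 | methyl {3-(3-methylbut-2-en-1-yl)-4-[(triisopropylsilyl)oxy]phenyl}acetate | COC(=O)Cc1ccc(O[Si](C(C)C)(C(C)C)C(C)C)c(CC=C(C)C)c1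
F5 | step 10 | methyl {3-{[(2R)-3,3-dimethyloxiran-2-yl]methyl}-4-[(triisopropylsilyl)oxy]phenyl}acetate | COC(=O)Cc1ccc(O[Si](C(C)C)(C(C)C)C(C)C)c(C[C@H]2OC2(C)C)c1
F6 | step 11 | (5Z)-3-(4-acetoxy-3-{[(2R)-3,3-dimethyloxiran-2-yl]methyl}phenyl)-5-[(7-acetoxy-2,2-dimethylchroman-6-yl)methylidene]-2-oxo-2,5-dihydrofuran-4-yl acetate | CC1(C)CCc2cc(/C=C3\OC(=O)C(c4ccc(OC(C)=O)c(C[C@H]5OC5(C)C)c4)=C3OC(C)=O)c(OC(C)=O)cc2O1
F7 | step 7 | N-methoxy-N-methyl-2-{3-(prop-2-en-1-yl)-4-[(triisopropylsilyl)oxy]phenyl}acetamide | CON(C)C(=O)Cc1ccc(O[Si](C(C)C)(C(C)C)C(C)C)c(CC=C)c1
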